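**Plan**

- Retrosynthesis: the 7-O and 3'-O galloyl esters and all benzyl ethers are cut last. The C3–OH and C2–H bonds go back to a flav-2-ene (C2=C3 enol ether). Ring C is then cut at C3–C4 and O1–C8a together, giving a ring-A 2-fluorobenzyl bromide and a ring-B acetophenone.
- Feature used: in ring A, C8a is meta to both oxygens (O5, O7), so a fluoride there is inductively activated for SNAr and not deactivated by resonance. The benzylic C4 sits on C4a, ortho/para to the same oxygens. Ring A is thus a C4/C8a 1,3-dielectrophile for the C3/O1 ambident enolate of the ketone.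
- Forward: rings A and B are prepared separately (benzyl on O5 and O4', MOM on O7 and O3'). Ring C is closed in one pot by enolate C-benzylation followed by enolate O-arylation. The esters are added after MOM removal.
- Stereochemistry: both stereocentres come from one asymmetric hydroboration–oxidation of C2=C3. Syn addition of H and B gives the 2,3-trans relationship, and the isopinocampheyl group on boron selects the face for (2R,3S).

Key step: step 8

Remark on the chemistry: ring C is closed at the enol ether oxidation level (O1 arrives as the ketone oxygen, C3 as the methyl carbon of the acetophenone), and the antipode of IpcBH2 made from (+)-α-pinene is assumed to lead to (2R,3S), by analogy with 1-arylcycloalkenes.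

**Route**

Step 1
Reactants: 1 5-fluororesorcinol
Product: 3 2-fluoro-4,6-dihydroxybenzaldehyde, via aryl iminium chloride 2 (not isolated)
Conditions: POCl3, DMF, MeCN, 0 → 25 °C; then H2O, 50 °C
Reagents that add atoms: N,N-dimethylformamide CN(C)C=O; water O
Why: Vilsmeier–Haack formylation should occur at the ring carbon ortho to one hydroxyl and para to the other (the site between OH and F), as resorcinols formylate there and not between the two hydroxyls, and hydrolysis of iminium salt 2 releases the aldehyde.

Step 2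
Reactants: 3 2-fluoro-4,6-dihydroxybenzaldehyde
Product: 4 2-fluoro-6-hydroxy-4-(methoxymethoxy)benzaldehyde
Conditions: MOMCl (1.05 equiv), iPr2NEt, CH2Cl2, 0 °C
Reagents that add atoms: chloromethyl methyl ether COCCl
Why: The 4-OH (para to the formyl group) is the more acidic and is not held in the intramolecular hydrogen bond that deactivates the 6-OH, so one equivalent of MOMCl should etherify it selectively (Williamson-type O-alkylation).

Step 3
Reactants: 4 2-fluoro-6-hydroxy-4-(methoxymethoxy)benzaldehyde
Product: 5 2-(benzyloxy)-6-fluoro-4-(methoxymethoxy)benzaldehyde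
Conditions: BnBr, K2CO3, Bu4NI (cat.), DMF, 25 °C
Reagents that add atoms: benzyl bromide BrCc1ccccc1
Why: Williamson benzylation of the remaining hydrogen-bonded ortho-hydroxyl needs only carbonate in DMF, and room temperature should leave the aldehyde-activated C–F bond untouched.

Step 4
Reactants: 5 2-(benzyloxy)-6-fluoro-4-(methoxymethoxy)benzaldehyde
Product: 6 [2-(benzyloxy)-6-fluoro-4-(methoxymethoxy)phenyl]methanol
Conditions: NaBH4, MeOH/THF, 0 °C
Reagents that add atoms: none
Why: Borohydride reduction of the aldehyde to the benzylic alcohol should leave the aryl fluoride, the MOM ether and the benzyl ether untouched.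

Step 5
Reactants: 6 [2-(benzyloxy)-6-fluoro-4-(methoxymethoxy)phenyl]methanol
Product: 7 1-(benzyloxy)-2-(bromomethyl)-3-fluoro-5-(methoxymethoxy)benzene
Conditions: CBr4, PPh3, CH2Cl2, 0 °C; used at once
Reagents that add atoms: tetrabromomethane BrC(Br)(Br)Br
Why: The Appel bromination runs under neutral conditions that spare the acid-labile MOM ether, and the electron-rich benzylic bromide is used at once as a solution because it is labile.

Step 6
Reactants: 8 3,4-dihydroxyacetophenone
Product: 9 1-[4-(benzyloxy)-3-hydroxyphenyl]ethan-1-one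
Conditions: BnBr (1.0 equiv), Li2CO3, DMF, 50 °C
Reagents that add atoms: benzyl bromide BrCc1ccccc1
Why: The 4-OH, para to the acetyl group, is the more acidic phenol, so a weak carbonate base and one equivalent of benzyl bromide should give the 4-O-benzyl ether selectively (Williamson ether synthesis).

Step 7
Reactants: 9 1-[4-(benzyloxy)-3-hydroxyphenyl]ethan-1-one
Product: 10 1-[4-(benzyloxy)-3-(methoxymethoxy)phenyl]ethan-1-one
Conditions: MOMCl, iPr2NEt, CH2Cl2, 0 → 25 °C
Reagents that add atoms: chloromethyl methyl ether COCCl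
Why: MOM etherification of the remaining phenol under amine base is routine and leaves the ketone untouched.

Step 8
Reactants: 10 1-[4-(benzyloxy)-3-(methoxymethoxy)phenyl]ethan-1-one; 7 1-(benzyloxy)-2-(bromomethyl)-3-fluoro-5-(methoxymethoxy)benzene
Product: 12 5-(benzyloxy)-2-[4-(benzyloxy)-3-(methoxymethoxy)phenyl]-7-(methoxymethoxy)-4H-chromene, via open-chain fluoro ketone 11 (not isolated)
Conditions: 10 (1.5 equiv), LiN(SiMe3)2, THF, −78 °C; 7, −78 → 0 °C; then KN(SiMe3)2 (1.0 equiv), 18-crown-6, toluene, 90 °C
Reagents that add atoms: none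
Why: Proposed new method: a formal [3+3] annulation in which the Li enolate of 10 is first C-benzylated at C3 by the SN2-reactive benzylic bromide 7 (C3–C4 bond, ketone 11), and the K (Z)-enolate of 11 then attacks C8a through oxygen and expels fluoride (SNAr through a Meisenheimer adduct, O1–C8a bond) to give the flav-2-ene; the closest known reaction types are the domino C-benzylation/O-arylation of 1,3-dicarbonyl compounds with 2-halobenzyl halides to 4H-chromenes and the base-mediated closure of benzofurans by enolate-oxygen SNAr on unactivated 2-fluoroarenes. Ring C closes by a 6-exo-trig addition–elimination at C8a, which is meta to both ring-A oxygens and therefore inductively activated without resonance deactivation. No stereocentre is created, since C2 and C3 leave the step as the enol ether double bond on which step 9 acts. The step needs mono- over di-alkylation and C- over O-alkylation in the first stage, which the Li enolate in THF at low temperature, the excess of 10 and the soft benzylic bromide should secure, and O- over C-arylation in the second, which is secured because attack of C3 on C8a would close a four-membered ring and because only C3 of the ketone carries enolisable hydrogen. One equivalent of KN(SiMe3)2 leaves no strong base once fluoride is lost, so the doubly activated C4 methylene of 12 should not be deprotonated.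

Step 9
Reactants: 12 5-(benzyloxy)-2-[4-(benzyloxy)-3-(methoxymethoxy)phenyl]-7-(methoxymethoxy)-4H-chromene
Product: 14 (2R,3S)-5-(benzyloxy)-2-[4-(benzyloxy)-3-(methoxymethoxy)phenyl]-7-(methoxymethoxy)-3,4-dihydro-2H-chromen-3-ol, via C3 isopinocampheylborane 13 (not isolated)
Conditions: IpcBH2 (from (+)-α-pinene), THF, −25 → 0 °C; then NaOH, H2O2, H2O, 0 → 25 °C
Reagents that add atoms: hydrogen peroxide OO
Why: In this asymmetric hydroboration–oxidation boron should add to C3 (β to O1 and remote from the C2 aryl group) and hydrogen to C2 on the same face, so that the aryl group and the C3–O bond formed with retention on oxidation are trans, while the isopinocampheyl group selects the face, as it does for 1-arylcycloalkenes, to give (2R,3S).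

Step 10
Reactants: 14 (2R,3S)-5-(benzyloxy)-2-[4-(benzyloxy)-3-(methoxymethoxy)phenyl]-7-(methoxymethoxy)-3,4-dihydro-2H-chromen-3-ol
Product: 15 (2R,3S)-5-(benzyloxy)-2-[4-(benzyloxy)-3-hydroxyphenyl]-3,4-dihydro-2H-chromene-3,7-diol
Conditions: HCl (cat.), MeOH/THF, 45 °C
Reagents that add atoms: none
Why: Acid-catalysed acetal exchange with methanol should remove both MOM groups as dimethoxymethane, while the benzyl ethers survive and the mild acid should not epimerise C2.

Step 11
Reactants: 16 3,4,5-tris(benzyloxy)benzoic acid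
Product: 17 3,4,5-tris(benzyloxy)benzoyl chloride
Conditions: (COCl)2, DMF (cat.), CH2Cl2, 0 → 25 °C
Reagents that add atoms: oxalyl chloride ClC(=O)C(Cl)=O
Why: Oxalyl chloride with catalytic DMF is the standard conversion of an aromatic acid into its acid chloride, with only gaseous by-products.

Step 12
Reactants: 15 (2R,3S)-5-(benzyloxy)-2-[4-(benzyloxy)-3-hydroxyphenyl]-3,4-dihydro-2H-chromene-3,7-diol; 17 3,4,5-tris(benzyloxy)benzoyl chloride
Product: 18 5,4'-di-O-benzylcatechin 7,3'-bis[3,4,5-tris(benzyloxy)benzoate]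
Conditions: 17 (2.1 equiv), Et3N, CH2Cl2, −20 → 0 °C
Reagents that add atoms: none
Why: Under amine base without DMAP at low temperature the two free phenols (O7 and O3', the only ones not benzylated) should be acylated much faster than the hindered secondary 3-OH (Einhorn-type acylation).

Step 13
Reactants: 18 5,4'-di-O-benzylcatechin 7,3'-bis[3,4,5-tris(benzyloxy)benzoate]
Product: 19 catechin 7,3'-di-O-gallate
Conditions: H2 (1 atm), Pd(OH)2/C, THF/MeOH, 25 °C
Reagents that add atoms: none
Why: Hydrogenolysis over Pd(OH)2/C should cleave all eight benzyl ethers while the aryl esters and the pyran C2–O bond persist, and neutral conditions with cold concentration are meant to suppress migration of the 3'-galloyl group to the freed 4'-OH.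

**Compound list**

1 | 5-fluororesorcinol (5-fluorobenzene-1,3-diol) | Oc1cc(O)cc(F)c1 | starting material
2 | N-[(2-fluoro-4,6-dihydroxyphenyl)methylidene]-N-methylmethanaminium chloride (aryl iminium chloride, formed in the flask, not isolated) | C[N+](C)=Cc1c(O)cc(O)cc1F.[Cl-] | intermediate
3 | 2-fluoro-4,6-dihydroxybenzaldehyde | O=Cc1c(O)cc(O)cc1F | intermediate
4 | 2-fluoro-6-hydroxy-4-(methoxymethoxy)benzaldehyde | COCOc1cc(O)c(C=O)c(F)c1 | intermediate
5 | 2-(benzyloxy)-6-fluoro-4-(methoxymethoxy)benzaldehyde | COCOc1cc(F)c(C=O)c(OCc2ccccc2)c1 | intermediate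
6 | [2-(benzyloxy)-6-fluoro-4-(methoxymethoxy)phenyl]methanol | COCOc1cc(F)c(CO)c(OCc2ccccc2)c1 | intermediate
7 | 1-(benzyloxy)-2-(bromomethyl)-3-fluoro-5-(methoxymethoxy)benzene | COCOc1cc(F)c(CBr)c(OCc2ccccc2)c1 | intermediate
8 | 3,4-dihydroxyacetophenone | CC(=O)c1ccc(O)c(O)c1 | starting material
9 | 1-[4-(benzyloxy)-3-hydroxyphenyl]ethan-1-one | CC(=O)c1ccc(OCc2ccccc2)c(O)c1 | intermediate
10 | 1-[4-(benzyloxy)-3-(methoxymethoxy)phenyl]ethan-1-one | CC(=O)c1ccc(OCc2ccccc2)c(OCOC)c1 | intermediate
11 | 3-[2-(benzyloxy)-6-fluoro-4-(methoxymethoxy)phenyl]-1-[4-(benzyloxy)-3-(methoxymethoxy)phenyl]propan-1-one (open-chain fluoro ketone, formed in the flask, not isolated) | COCOc1cc(F)c(CCC(=O)c2ccc(OCc3ccccc3)c(OCOC)c2)c(OCc2ccccc2)c1 | intermediate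
12 | 5-(benzyloxy)-2-[4-(benzyloxy)-3-(methoxymethoxy)phenyl]-7-(methoxymethoxy)-4H-chromene (flav-2-ene) | COCOc1cc2OC(c3ccc(OCc4ccccc4)c(OCOC)c3)=CCc2c(OCc2ccccc2)c1 | intermediate
13 | (flavan-3-yl)(isopinocampheyl)borane, boron on C3 trans to the C2 aryl group, same spatial arrangement at C2 and C3 as in 14 (formed in the flask, not isolated) | C[C@H]1[C@H]([BH][C@H]2Cc3c(OCc4ccccc4)cc(OCOC)cc3O[C@@H]2c2ccc(OCc3ccccc3)c(OCOC)c2)C[C@@H]2C[C@H]1C2(C)C | intermediate
14 | (2R,3S)-5-(benzyloxy)-2-[4-(benzyloxy)-3-(methoxymethoxy)phenyl]-7-(methoxymethoxy)-3,4-dihydro-2H-chromen-3-ol | COCOc1cc2O[C@H](c3ccc(OCc4ccccc4)c(OCOC)c3)[C@@H](O)Cc2c(OCc2ccccc2)c1 | intermediate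
15 | (2R,3S)-5-(benzyloxy)-2-[4-(benzyloxy)-3-hydroxyphenyl]-3,4-dihydro-2H-chromene-3,7-diol (5,4'-di-O-benzylcatechin) | Oc1cc2O[C@H](c3ccc(OCc4ccccc4)c(O)c3)[C@@H](O)Cc2c(OCc2ccccc2)c1 | intermediate
16 | 3,4,5-tris(benzyloxy)benzoic acid | OC(=O)c1cc(OCc2ccccc2)c(OCc2ccccc2)c(OCc2ccccc2)c1 | starting material
17 | 3,4,5-tris(benzyloxy)benzoyl chloride | ClC(=O)c1cc(OCc2ccccc2)c(OCc2ccccc2)c(OCc2ccccc2)c1 | intermediate
18 | (2R,3S)-5,4'-di-O-benzylcatechin 7,3'-bis[3,4,5-tris(benzyloxy)benzoate] | O=C(Oc1cc2O[C@H](c3ccc(OCc4ccccc4)c(OC(=O)c4cc(OCc5ccccc5)c(OCc5ccccc5)c(OCc5ccccc5)c4)c3)[C@@H](O)Cc2c(OCc2ccccc2)c1)c1cc(OCc2ccccc2)c(OCc2ccccc2)c(OCc2ccccc2)c1 | intermediate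
19 | catechin 7,3'-di-O-gallate, (2R,3S) | O=C(Oc1cc(O)c2c(c1)O[C@H](c1ccc(O)c(OC(=O)c3cc(O)c(O)c(O)c3)c1)[C@@H](O)C2)c1cc(O)c(O)c(O)c1 | target

**Step count**

Total: 13 steps. Longest linear sequence: 10 steps (steps 1, 2, 3, 4, 5, 8, 9, 10, 12, 13).

**Steps most likely to fail**

1. Step 8. The labile benzylic bromide may decompose, or the enolate may be alkylated twice before ring closure, and displacement of fluoride by the enolate oxygen on the electron-rich ring may be sluggish. The fallback uses known reactions, sets out from ketone 10 and comes back at 12. Commercial 5-bromoresorcinol is formylated with POCl3/DMF to 2-bromo-4,6-dihydroxybenzaldehyde F1. This is protected as in steps 2 and 3 to 2-bromo-6-hydroxy-4-(methoxymethoxy)benzaldehyde F2 and then 2-(benzyloxy)-6-bromo-4-(methoxymethoxy)benzaldehyde F3. Claisen–Schmidt condensation of F3 with 10 (KOH, EtOH, 25 °C) should give the (E)-chalcone F4. Conjugate reduction ([(Ph3P)CuH]6 cat., PhSiH3, toluene, 25 °C) should give the saturated bromo ketone F5. Ullmann-type intramolecular O-arylation of its enolate (CuI, 1,10-phenanthroline, K3PO4, DMF, 105 °C) then closes ring C to 12. A copper-catalysed C–O coupling on an isolated ketone thus replaces the one-pot alkylation/SNAr.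

2. Step 9. The chiral borane may show poor facial selectivity toward the trisubstituted enol ether; the trans relationship is not at risk, the enantiomeric purity is. The fallback sets out from 12 and comes back at 14. Hydroboration–oxidation with BH3·SMe2, then NaOH/H2O2, should give the racemic trans alcohol, that is 14 mixed with its (2S,3R) enantiomer F6. Enantioselective acetylation with immobilised Candida antarctica lipase B and vinyl acetate (MTBE, 35 °C) separates the two. 14 is collected as the unreacted alcohol if it is the slower-reacting enantiomer, or otherwise as its (2R,3S) 3-O-acetate F7, which K2CO3/MeOH returns to 14.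

3. Step 12. Chemoselectivity between the phenols and the secondary 3-hydroxyl may be lost (over-acylation or incomplete acylation). The fallback sets out from 14 and comes back at 19. 14 is O-benzylated at the 3-hydroxyl (NaH, BnBr, Bu4NI, DMF, 0 → 25 °C) to the 3-O-benzyl ether F8. The MOM groups are removed as in step 10 to give the diphenol F9. Exhaustive acylation with 17 (Et3N, DMAP, CH2Cl2, 25 °C) gives the fully protected diester F10. Hydrogenolysis under the conditions of step 13 then cleaves nine benzyl ethers to give 19.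

**Further compounds**

F1 | step 8 | 2-bromo-4,6-dihydroxybenzaldehyde | O=Cc1c(O)cc(O)cc1Br
F2 | step 8 | 2-bromo-6-hydroxy-4-(methoxymethoxy)benzaldehyde | COCOc1cc(O)c(C=O)c(Br)c1
F3 | step 8 | 2-(benzyloxy)-6-bromo-4-(methoxymethoxy)benzaldehyde | COCOc1cc(Br)c(C=O)c(OCc2ccccc2)c1
F4 | step 8 | (E)-chalcone, (E)-3-[2-(benzyloxy)-6-bromo-4-(methoxymethoxy)phenyl]-1-[4-(benzyloxy)-3-(methoxymethoxy)phenyl]prop-2-en-1-one | COCOc1cc(Br)c(/C=C/C(=O)c2ccc(OCc3ccccc3)c(OCOC)c2)c(OCc2ccccc2)c1
F5 | step 8 | saturated bromo ketone, 3-[2-(benzyloxy)-6-bromo-4-(methoxymethoxy)phenyl]-1-[4-(benzyloxy)-3-(methoxymethoxy)phenyl]propan-1-one | COCOc1cc(Br)c(CCC(=O)c2ccc(OCc3ccccc3)c(OCOC)c2)c(OCc2ccccc2)c1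
F6 | step 9 | (2S,3R) enantiomer of 14 (present with 14 in the racemate) | COCOc1cc2O[C@@H](c3ccc(OCc4ccccc4)c(OCOC)c3)[C@H](O)Cc2c(OCc2ccccc2)c1
F7 | step 9 | (2R,3S) 3-O-acetate of 14 | COCOc1cc2O[C@H](c3ccc(OCc4ccccc4)c(OCOC)c3)[C@@H](OC(C)=O)Cc2c(OCc2ccccc2)c1
F8 | step 12 | 3-O-benzyl ether of 14, (2R,3S)-3,5-bis(benzyloxy)-2-[4-(benzyloxy)-3-(methoxymethoxy)phenyl]-7-(methoxymethoxy)chromane | COCOc1cc2O[C@H](c3ccc(OCc4ccccc4)c(OCOC)c3)[C@@H](OCc3ccccc3)Cc2c(OCc2ccccc2)c1
F9 | step 12 | diphenol, (2R,3S)-3,5-bis(benzyloxy)-2-[4-(benzyloxy)-3-hydroxyphenyl]chroman-7-ol | Oc1cc2O[C@H](c3ccc(OCc4ccccc4)c(O)c3)[C@@H](OCc3ccccc3)Cc2c(OCc2ccccc2)c1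
F10 | step 12 | fully protected diester, (2R,3S)-3,5,4'-tri-O-benzylcatechin 7,3'-bis[3,4,5-tris(benzyloxy)benzoate] | O=C(Oc1cc2O[C@H](c3ccc(OCc4ccccc4)c(OC(=O)c4cc(OCc5ccccc5)c(OCc5ccccc5)c(OCc5ccccc5)c4)c3)[C@@H](OCc3ccccc3)Cc2c(OCc2ccccc2)c1)c1cc(OCc2ccccc2)c(OCc2ccccc2)c(OCc2ccccc2)c1
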